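The flavone is cut at the O1–C8a bond of ring C. Ring A of the target bears oxygen on five neighbouring carbons, C5 through C8a. A ring A that already has its four ether oxygens at C5–C8 but still a hydrogen at C8a is a strong electron donor, and anodic oxidation should let the enol oxygen of a 1,3-diketone bond to C8a, so that ring C closes and the fifth oxygen arrives in one operation. The precursor is a 1,3-diarylpropane-1,3-dione with a 2,4-bis(benzyloxy)-3,5-dimethoxyphenyl ring A and an electron-poor 3,5-diacetoxy-4-methoxyphenyl ring B, assembled by Claisen condensation of a syringol-derived acetophenone with a protected 4-O-methylgallate.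

Key step: step 10

Remark: the 1,3-diketones 14, 15 and 16 are drawn as diketo tautomers; they should exist mainly as hydrogen-bonded enols, and the enol is the form that cyclises in step 10.

Step 1
Reactants: 1 2,6-dimethoxyphenol (syringol); 2 benzyl bromide
Product: 3 2-(benzyloxy)-1,3-dimethoxybenzene
Conditions: K2CO3, DMF, 60 °C
Reagents that add atoms: benzyl bromide 2, BrCc1ccccc1
Why: Williamson ether synthesis, in which the phenoxide of 1 displaces bromide from 2; the ether masks the future C7 oxygen and turns the next bromination away from the position para to the free hydroxyl.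

Step 2
Reactants: 3 2-(benzyloxy)-1,3-dimethoxybenzene
Product: 4 2-(benzyloxy)-4-bromo-1,3-dimethoxybenzene
Conditions: NBS, MeCN, 0 °C → rt
Reagents that add atoms: N-bromosuccinimide, O=C1CCC(=O)N1Br
Why: Electrophilic aromatic bromination; the flanked central benzyloxy group is twisted out of conjugation, so attack should occur at C4, para to one methoxy and ortho to the other, as is usual for 1,2,3-trialkoxybenzenes.

Step 3
Reactants: 4 2-(benzyloxy)-4-bromo-1,3-dimethoxybenzene
Product: 7 3-(benzyloxy)-2,4-dimethoxyphenol, via aryllithium 5 (not isolated), via dimethyl arylboronate 6 (not isolated)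
Conditions: n-BuLi, THF, −78 °C; B(OMe)3, −78 °C → rt; AcOH, 30% aq. H2O2, 0 °C → rt
Reagents that add atoms: hydrogen peroxide, OO (the new oxygen of 7); trimethyl borate, COB(OC)OC (kept only in intermediate 6); n-butyllithium, [Li]CCCC (lithium kept only in intermediate 5)
Why: Bromine–lithium exchange, borylation and boronate oxidation (aryl migration from boron to oxygen) should turn C–Br into C–OH at low temperature without touching the benzyl ether.

Step 4
Reactants: 7 3-(benzyloxy)-2,4-dimethoxyphenol
Product: 8 3-(benzyloxy)-6-bromo-2,4-dimethoxyphenol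
Conditions: NBS, i-Pr2NH (cat.), CH2Cl2, 0 °C
Reagents that add atoms: N-bromosuccinimide, O=C1CCC(=O)N1Br
Why: Amine-catalysed ortho-bromination of a phenol (electrophilic aromatic substitution); the hydroxyl is the strongest donor, its para position and one ortho position carry methoxy groups, so bromine should enter at the single free ortho carbon C6.

Step 5
Reactants: 8 3-(benzyloxy)-6-bromo-2,4-dimethoxyphenol; 2 benzyl bromide
Product: 9 2,4-bis(benzyloxy)-1-bromo-3,5-dimethoxybenzene
Conditions: K2CO3, DMF, 60 °C
Reagents that add atoms: benzyl bromide 2, BrCc1ccccc1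
Why: Williamson ether synthesis on the hindered but acidic phenol protects the future C5 oxygen, which must not be free in the diketone or it would close ring C by simple dehydration on the wrong oxygen.

Step 6
Reactants: 9 2,4-bis(benzyloxy)-1-bromo-3,5-dimethoxybenzene
Product: 11 1-[2,4-bis(benzyloxy)-3,5-dimethoxyphenyl]ethan-1-one, via aryllithium 10 (not isolated)
Conditions: n-BuLi, THF, −78 °C; MeC(O)N(OMe)Me, −78 → 0 °C; 1 M HCl
Reagents that add atoms: N-methoxy-N-methylacetamide, CC(=O)N(C)OC; n-butyllithium, [Li]CCCC (lithium kept only in intermediate 10)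
Why: Bromine–lithium exchange followed by Weinreb ketone synthesis places the acetyl group exactly ortho to the C5 oxygen through a chelated tetrahedral intermediate, without any Lewis acid that could cleave the benzyl ethers.

Step 7
Reactants: 12 methyl 3,5-dihydroxy-4-methoxybenzoate
Product: 13 methyl 4-methoxy-3,5-bis(methoxymethoxy)benzoate
Conditions: MOMCl, i-Pr2NEt, CH2Cl2, 0 °C → rt
Reagents that add atoms: chloromethyl methyl ether, COCCl
Why: O-alkylation of both phenols with an α-chloro ether (acetal protection) gives ethers that survive the strongly basic Claisen step and are released by dilute acid.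

Step 8
Reactants: 11 1-[2,4-bis(benzyloxy)-3,5-dimethoxyphenyl]ethan-1-one; 13 methyl 4-methoxy-3,5-bis(methoxymethoxy)benzoate
Product: 15 1-[2,4-bis(benzyloxy)-3,5-dimethoxyphenyl]-3-(3,5-dihydroxy-4-methoxyphenyl)propane-1,3-dione, via bis(methoxymethyl) diketone 14 (not isolated)
Conditions: NaH, THF, 65 °C (11 added slowly to 13 and NaH); then HCl, MeOH, 45 °C
Reagents that add atoms: none
Why: Crossed Claisen condensation of the sodium enolate of 11 with the non-enolisable ester 13 is driven by deprotonation of the 1,3-diketone, and methanolic HCl then removes both acetals by transacetalisation while benzyl ethers and the diketone should be stable.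

Step 9
Reactants: 15 1-[2,4-bis(benzyloxy)-3,5-dimethoxyphenyl]-3-(3,5-dihydroxy-4-methoxyphenyl)propane-1,3-dione
Product: 16 1-[2,4-bis(benzyloxy)-3,5-dimethoxyphenyl]-3-(3,5-diacetoxy-4-methoxyphenyl)propane-1,3-dione
Conditions: Ac2O, pyridine, CH2Cl2, 0 °C → rt
Reagents that add atoms: acetic anhydride, CC(=O)OC(C)=O
Why: Phenol O-acetylation (nucleophilic acyl substitution) should be much faster than acylation of the hydrogen-bonded diketone enol, and the two acetates make ring B electron-poor for the electrolysis.

Step 10
Reactants: 16 1-[2,4-bis(benzyloxy)-3,5-dimethoxyphenyl]-3-(3,5-diacetoxy-4-methoxyphenyl)propane-1,3-dione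
Product: 17 2-(3,5-diacetoxy-4-methoxyphenyl)-5,7-bis(benzyloxy)-6,8-dimethoxy-4H-chromen-4-one
Conditions: constant-current electrolysis, undivided cell, graphite anode, Pt cathode, Bu4NBF4 (0.1 M), HFIP/CH2Cl2 (4:1), rt, about 2.2 F per mole
Reagents that add atoms: none
Why: Proposed new method: the tetra-alkoxy ring A is the most easily oxidised part of 16, so the anode should convert it into a radical cation that HFIP stabilises, the enol oxygen on C2 adds to C8a, and a second electron transfer with loss of the C8a proton restores aromaticity while protons are reduced to H2 at the cathode. The closest known reaction types are anodic dehydrogenative lactonisation of biaryl-2-carboxylic acids and oxidant-mediated cyclisation of enols or phenols onto electron-rich arenes. Ring C is closed as a six-membered ring by attack of oxygen on an arene carbon, endo with respect to the C4a–C8a bond, whereas closure through C3 would need a four-membered ring, and no stereocentre is formed. The step needs attack at C8a and not at ring B or at an ipso carbon: C8a is the only C–H ortho to the ketone on ring A and sits ortho to the methoxy at C8 and para to the methoxy at C6, while ring B carries two acetoxy groups and a single ether. Addition at the benzyloxy-bearing C5 cannot end in proton loss and should be reversible. Overoxidation should be limited by the charge passed and by the weaker donor character of O1 in the chromone.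

Step 11
Reactants: 17 2-(3,5-diacetoxy-4-methoxyphenyl)-5,7-bis(benzyloxy)-6,8-dimethoxy-4H-chromen-4-one
Product: 19 5,7-dihydroxy-2-(3,5-dihydroxy-4-methoxyphenyl)-6,8-dimethoxy-4H-chromen-4-one, via ring B diphenol 18 (not isolated)
Conditions: K2CO3 (2.5 equiv), MeOH/THF, rt; AcOH; then H2 (1 atm), Pd/C, rt
Reagents that add atoms: none
Why: Base-mediated transesterification (methanolysis) removes the two aryl acetates, and after neutralisation heterogeneous hydrogenolysis cleaves the two benzyl ethers to toluene, conditions that should leave the methyl ethers and the chromone untouched.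

Compound list (no compound of the main route has a stereocentre)

1 | 2,6-dimethoxyphenol (syringol) | COc1cccc(OC)c1O | starting material
2 | benzyl bromide | BrCc1ccccc1 | starting material
3 | 2-(benzyloxy)-1,3-dimethoxybenzene | COc1cccc(OC)c1OCc1ccccc1 | intermediate
4 | 2-(benzyloxy)-4-bromo-1,3-dimethoxybenzene | COc1ccc(Br)c(OC)c1OCc1ccccc1 | intermediate
5 | [3-(benzyloxy)-2,4-dimethoxyphenyl]lithium (formed in the flask in step 3) | COc1ccc([Li])c(OC)c1OCc1ccccc1 | intermediate
6 | dimethyl [3-(benzyloxy)-2,4-dimethoxyphenyl]boronate (formed in the flask in step 3) | COc1ccc(B(OC)OC)c(OC)c1OCc1ccccc1 | intermediate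
7 | 3-(benzyloxy)-2,4-dimethoxyphenol | COc1ccc(O)c(OC)c1OCc1ccccc1 | intermediate
8 | 3-(benzyloxy)-6-bromo-2,4-dimethoxyphenol | COc1cc(Br)c(O)c(OC)c1OCc1ccccc1 | intermediate
9 | 2,4-bis(benzyloxy)-1-bromo-3,5-dimethoxybenzene | COc1cc(Br)c(OCc2ccccc2)c(OC)c1OCc1ccccc1 | intermediate
10 | [2,4-bis(benzyloxy)-3,5-dimethoxyphenyl]lithium (formed in the flask in step 6) | COc1cc([Li])c(OCc2ccccc2)c(OC)c1OCc1ccccc1 | intermediate
11 | 1-[2,4-bis(benzyloxy)-3,5-dimethoxyphenyl]ethan-1-one | COc1cc(C(C)=O)c(OCc2ccccc2)c(OC)c1OCc1ccccc1 | intermediate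
12 | methyl 3,5-dihydroxy-4-methoxybenzoate (methyl 4-O-methylgallate) | COC(=O)c1cc(O)c(OC)c(O)c1 | starting material
13 | methyl 4-methoxy-3,5-bis(methoxymethoxy)benzoate | COCOc1cc(C(=O)OC)cc(OCOC)c1OC | intermediate
14 | 1-[2,4-bis(benzyloxy)-3,5-dimethoxyphenyl]-3-[4-methoxy-3,5-bis(methoxymethoxy)phenyl]propane-1,3-dione (formed in the flask in step 8) | COCOc1cc(C(=O)CC(=O)c2cc(OC)c(OCc3ccccc3)c(OC)c2OCc2ccccc2)cc(OCOC)c1OC | intermediate
15 | 1-[2,4-bis(benzyloxy)-3,5-dimethoxyphenyl]-3-(3,5-dihydroxy-4-methoxyphenyl)propane-1,3-dione | COc1c(O)cc(cc1O)C(=O)CC(=O)c1cc(OC)c(OCc2ccccc2)c(OC)c1OCc1ccccc1 | intermediate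
16 | 1-[2,4-bis(benzyloxy)-3,5-dimethoxyphenyl]-3-(3,5-diacetoxy-4-methoxyphenyl)propane-1,3-dione (precursor of the key step) | COc1c(OC(C)=O)cc(cc1OC(C)=O)C(=O)CC(=O)c1cc(OC)c(OCc2ccccc2)c(OC)c1OCc1ccccc1 | intermediate
17 | 2-(3,5-diacetoxy-4-methoxyphenyl)-5,7-bis(benzyloxy)-6,8-dimethoxy-4H-chromen-4-one (product of the key step) | COc1c(OC(C)=O)cc(cc1OC(C)=O)-c1cc(=O)c2c(OCc3ccccc3)c(OC)c(OCc3ccccc3)c(OC)c2o1 | intermediate
18 | 5,7-bis(benzyloxy)-2-(3,5-dihydroxy-4-methoxyphenyl)-6,8-dimethoxy-4H-chromen-4-one (formed in the flask in step 11) | COc1c(O)cc(cc1O)-c1cc(=O)c2c(OCc3ccccc3)c(OC)c(OCc3ccccc3)c(OC)c2o1 | intermediate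
19 | 5,7-dihydroxy-2-(3,5-dihydroxy-4-methoxyphenyl)-6,8-dimethoxy-4H-chromen-4-one | COc1c(O)cc(-c2cc(=O)c3c(O)c(OC)c(O)c(OC)c3o2)cc1O | target

Total step count: 11.
Longest linear sequence: 10 steps (steps 1–6 and 8–11 from syringol); step 7 is the only step of the ring B branch.

Steps most likely to fail

Step 10 (anodic ring closure). The radical cation may be trapped at an alkoxy-bearing carbon and then dealkylated to quinone-type material. A benzyl group may be lost oxidatively, two diketones may couple through C3, or the flavone may be oxidised further. The fallback uses known chemistry and makes the O1–C8a bond by copper-catalysed Ullmann-type O-arylation of a C8a bromide. It sets out from acetophenone 11. Bromination with NBS in MeCN at the only aromatic C–H should give 1-[2,4-bis(benzyloxy)-6-bromo-3,5-dimethoxyphenyl]ethan-1-one F1. Claisen condensation of F1 with ester 13 (NaH, THF, 65 °C) should give 1-[2,4-bis(benzyloxy)-6-bromo-3,5-dimethoxyphenyl]-3-[4-methoxy-3,5-bis(methoxymethoxy)phenyl]propane-1,3-dione F2. CuI, 1,10-phenanthroline and Cs2CO3 in DMF at 90 °C should join the enolate oxygen to the brominated carbon and give 5,7-bis(benzyloxy)-6,8-dimethoxy-2-[4-methoxy-3,5-bis(methoxymethoxy)phenyl]-4H-chromen-4-one F3. HCl in MeOH should then remove the two acetals and give 18, where the fallback comes back to the route before the hydrogenolysis stage of step 11.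

Step 8 (Claisen condensation). Acylation of the hindered enolate by the electron-rich ester may be slow, so that self-condensation of ketone 11 or retro-Claisen cleavage of the product competes. The fallback replaces acyl substitution by aldol addition and oxidation, and sets out from ester 13. Reduction with LiAlH4 in THF should give [4-methoxy-3,5-bis(methoxymethoxy)phenyl]methanol F4, and oxidation with MnO2 in CH2Cl2 should give 4-methoxy-3,5-bis(methoxymethoxy)benzaldehyde F5. The lithium enolate of 11 (LDA, THF, −78 °C) should add to F5 to give racemic 1-[2,4-bis(benzyloxy)-3,5-dimethoxyphenyl]-3-hydroxy-3-[4-methoxy-3,5-bis(methoxymethoxy)phenyl]propan-1-one F6. Its stereocentre is removed by Dess–Martin oxidation to diketone 14, where the fallback comes back to the route at the acid stage of step 8.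

Step 4 (ortho-bromination of the phenol). Bromine may enter at the other free ring carbon or twice, or the electron-rich phenol may be oxidised to a quinone. The fallback introduces the carbon substituent ortho to the hydroxyl directly by magnesium-mediated formylation, and sets out from phenol 7. MgCl2, Et3N and paraformaldehyde in MeCN at reflux should give 4-(benzyloxy)-2-hydroxy-3,5-dimethoxybenzaldehyde F7. Benzylation with 2 and K2CO3 in DMF should give 2,4-bis(benzyloxy)-3,5-dimethoxybenzaldehyde F8. MeMgBr in THF should give racemic 1-[2,4-bis(benzyloxy)-3,5-dimethoxyphenyl]ethan-1-ol F9, and oxidation with MnO2 should give acetophenone 11, where the fallback comes back to the route; steps 5 and 6 are by-passed as well.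

Further compounds

F1 | step 10 | 1-[2,4-bis(benzyloxy)-6-bromo-3,5-dimethoxyphenyl]ethan-1-one | COc1c(Br)c(C(C)=O)c(OCc2ccccc2)c(OC)c1OCc1ccccc1
F2 | step 10 | 1-[2,4-bis(benzyloxy)-6-bromo-3,5-dimethoxyphenyl]-3-[4-methoxy-3,5-bis(methoxymethoxy)phenyl]propane-1,3-dione | COCOc1cc(C(=O)CC(=O)c2c(Br)c(OC)c(OCc3ccccc3)c(OC)c2OCc2ccccc2)cc(OCOC)c1OC
F3 | step 10 | 5,7-bis(benzyloxy)-6,8-dimethoxy-2-[4-methoxy-3,5-bis(methoxymethoxy)phenyl]-4H-chromen-4-one | COCOc1cc(cc(OCOC)c1OC)-c1cc(=O)c2c(OCc3ccccc3)c(OC)c(OCc3ccccc3)c(OC)c2o1
F4 | step 8 | [4-methoxy-3,5-bis(methoxymethoxy)phenyl]methanol | COCOc1cc(CO)cc(OCOC)c1OC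
F5 | step 8 | 4-methoxy-3,5-bis(methoxymethoxy)benzaldehyde | COCOc1cc(C=O)cc(OCOC)c1OC
F6 | step 8 | 1-[2,4-bis(benzyloxy)-3,5-dimethoxyphenyl]-3-hydroxy-3-[4-methoxy-3,5-bis(methoxymethoxy)phenyl]propan-1-one (racemic) | COCOc1cc(C(O)CC(=O)c2cc(OC)c(OCc3ccccc3)c(OC)c2OCc2ccccc2)cc(OCOC)c1OC
F7 | step 4 | 4-(benzyloxy)-2-hydroxy-3,5-dimethoxybenzaldehyde | COc1cc(C=O)c(O)c(OC)c1OCc1ccccc1
F8 | step 4 | 2,4-bis(benzyloxy)-3,5-dimethoxybenzaldehyde | COc1cc(C=O)c(OCc2ccccc2)c(OC)c1OCc1ccccc1
F9 | step 4 | 1-[2,4-bis(benzyloxy)-3,5-dimethoxyphenyl]ethan-1-ol (racemic) | COc1cc(C(C)O)c(OCc2ccccc2)c(OC)c1OCc1ccccc1
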